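**Retrosynthetic overview**
- The enal is made last, by allylic oxidation of an isopropenyl group. The side-chain ester is disconnected to the (R)-carbinol plus (R)-2-methylbutanoic acid, and the carbinol to the aryl methyl ketone.
- The trans-3-acyloxy-2-isopropenyl-2,3-dihydrobenzofuran comes from 6-acetyl-2,2-dimethyl-2H-chromene and 3-methylbutanoic acid by an enantioselective oxidative 1,2-shift of the ring oxygen (pyran to furan ring contraction). This is the key step and sets both ring stereocentres.
- The chromene comes from 4-bromophenol and prenal; the acetyl group comes from a Weinreb amide.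
- Ring order: benzene ring bought, 2H-pyran ring formed in step 1, contracted to the dihydrofuran ring in step 3.

Assumption: the (R,R)-lactate aryl iodide is assumed to deliver iodine to the alkene face that leads to (2R,3S)-12 (if the sense is opposite, its enantiomer is used unchanged otherwise), and (R)-2-methylbutanoic acid is bought as the single enantiomer.

**Step 1**
Reactants: 1 4-bromophenol; 2 3-methylbut-2-enal
Product: 4 6-bromo-2,2-dimethyl-2H-chromene, via o-quinone methide 3 (not isolated)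
Conditions: PhB(OH)2 (1 equiv), AcOH, toluene, reflux, Dean–Stark
Reagents that add atoms: none
Why: Phenylboronic acid templates the ortho-selective condensation of the phenol with the enal to the o-quinone methide, which closes by oxa-6π electrocyclisation to the 2H-chromene; no stereocentre is formed.

**Step 2**
Reactants: 4 6-bromo-2,2-dimethyl-2H-chromene; 5 N-methoxy-N-methylacetamide
Product: 8 1-(2,2-dimethyl-2H-chromen-6-yl)ethan-1-one, via aryllithium 6 (not isolated), via lithium hemiaminal 7 (not isolated)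
Conditions: n-BuLi (1.05 equiv), THF, −78 °C; then 5, −78 → 0 °C; aq. NH4Cl
Reagents that add atoms: none
Why: Fast bromine–lithium exchange followed by Weinreb ketone synthesis, where the chelated adduct stops addition at the ketone stage; no stereocentre is formed.

**Step 3**
Reactants: 8 1-(2,2-dimethyl-2H-chromen-6-yl)ethan-1-one; 9 3-methylbutanoic acid
Product: 12 (2R,3S)-5-acetyl-2-(prop-1-en-2-yl)-2,3-dihydro-1-benzofuran-3-yl 3-methylbutanoate, via alkyl(aryl)-λ3-iodane 10 (not isolated), via tertiary carbocation 11 (not isolated)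
Conditions: dimethyl (2R,2'R)-2,2'-[(2-iodo-1,3-phenylene)bis(oxy)]dipropanoate (20 mol %), mCPBA (1.1 equiv, slow addition), 9 (8 equiv), TfOH (10 mol %), 4 Å MS, CH2Cl2, −20 °C
Reagents that add atoms: none
Why: Proposed new method: the chiral aryl-I(III) dicarboxylate made in the flask by mCPBA adds face-selectively to C3=C4 with iodine at C3 and anti attack of the acid at benzylic C4 (this sets C3 of the product as S); in the trans-diequatorial adduct 10 (the gem-dimethyl group disfavours the diaxial conformer needed for acyloxy participation) the O1–C2 bond is antiperiplanar to C3–I, so loss of the aryl iodide is assisted by a 1,2-shift of O1 from C2 to C3 with inversion (this sets C2 as R, trans to the ester), and the tertiary cation 11 loses a methyl proton to give the isopropenyl group; the 6-acetyl group tempers free ionisation at C4 and the competing aryl shift, which would leave a poorly stabilised acyloxy-carbenium ion; the closest known reaction types are the enantioselective iodine(I/III)-catalysed vicinal diacyloxylation of styrenes, iodine(III)-induced ring contraction of 1,2-dihydronaphthalenes, and the sulfonate-triggered contraction of 2,2-dimethylchroman-3-ols to 2-isopropenyl-2,3-dihydrobenzofurans.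

**Step 4**
Reactants: 12 (2R,3S)-5-acetyl-2-(prop-1-en-2-yl)-2,3-dihydro-1-benzofuran-3-yl 3-methylbutanoate
Product: 13 (2R,3S)-5-[(1R)-1-hydroxyethyl]-2-(prop-1-en-2-yl)-2,3-dihydro-1-benzofuran-3-yl 3-methylbutanoate
Conditions: RuCl[(R,R)-TsDPEN](p-cymene) (1 mol %), HCO2H/Et3N (5:2), CH2Cl2, 30 °C
Reagents that add atoms: none
Why: Noyori–Ikariya asymmetric transfer hydrogenation of the aryl methyl ketone, where the (R,R)-catalyst gives the (R)-1-arylethanol under catalyst control while the ester, the alkene and the remote stereocentres are untouched.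

**Step 5**
Reactants: 13 (2R,3S)-5-[(1R)-1-hydroxyethyl]-2-(prop-1-en-2-yl)-2,3-dihydro-1-benzofuran-3-yl 3-methylbutanoate; 14 (2R)-2-methylbutanoic acid
Product: 15 (1R)-1-[(2R,3S)-3-(3-methylbutanoyloxy)-2-(prop-1-en-2-yl)-2,3-dihydro-1-benzofuran-5-yl]ethyl (2R)-2-methylbutanoate
Conditions: DIC (1.3 equiv), DMAP (10 mol %), CH2Cl2, 0 °C → rt
Reagents that add atoms: none
Why: Steglich esterification forms the O–acyl bond, so the carbinol configuration is retained, and at low DMAP loading and 0 °C the α-stereocentre of the simple alkanoic acid is not epimerised.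

**Step 6**
Reactants: 15 (1R)-1-[(2R,3S)-3-(3-methylbutanoyloxy)-2-(prop-1-en-2-yl)-2,3-dihydro-1-benzofuran-5-yl]ethyl (2R)-2-methylbutanoate
Product: 17 (1R)-1-[(2R,3S)-3-(3-methylbutanoyloxy)-2-(3-oxoprop-1-en-2-yl)-2,3-dihydro-1-benzofuran-5-yl]ethyl (2R)-2-methylbutanoate, via allylic alcohol 16 (not isolated)
Conditions: SeO2 (2 equiv), 1,4-dioxane, 80 °C
Reagents that add atoms: selenium dioxide, O=[Se]=O
Why: Riley allylic oxidation, in which the ene reaction at the isopropenyl methyl and a [2,3]-shift give the allylic alcohol, which is oxidised on to the conjugated enal without touching any stereocentre.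

**Compound list**
1 | 4-bromophenol | Oc1ccc(Br)cc1 | starting material
2 | 3-methylbut-2-enal | CC(C)=CC=O | starting material
3 | (6Z)-4-bromo-6-(3-methylbut-2-en-1-ylidene)cyclohexa-2,4-dien-1-one (o-quinone methide) | CC(C)=C/C=C1/C=C(Br)C=CC1=O | intermediate (not isolated)
4 | 6-bromo-2,2-dimethyl-2H-chromene | CC1(C)C=Cc2cc(Br)ccc2O1 | intermediate
5 | N-methoxy-N-methylacetamide | CC(=O)N(C)OC | starting material
6 | (2,2-dimethyl-2H-chromen-6-yl)lithium | [Li]c1ccc2OC(C)(C)C=Cc2c1 | intermediate (not isolated)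
7 | lithium 1-(2,2-dimethyl-2H-chromen-6-yl)-1-[methoxy(methyl)amino]ethan-1-olate (transient, racemic at the new carbon) | CC(O[Li])(N(C)OC)c1ccc2OC(C)(C)C=Cc2c1 | intermediate (not isolated)
8 | 1-(2,2-dimethyl-2H-chromen-6-yl)ethan-1-one | CC(=O)c1ccc2OC(C)(C)C=Cc2c1 | intermediate
9 | 3-methylbutanoic acid | CC(C)CC(=O)O | starting material
10 | [(3R,4S)-6-acetyl-2,2-dimethyl-4-(3-methylbutanoyloxy)chroman-3-yl]{2,6-bis[(1R)-2-methoxy-1-methyl-2-oxoethoxy]phenyl}-λ3-iodanyl 3-methylbutanoate | CC1(C)Oc2ccc(C(C)=O)cc2[C@H](OC(=O)CC(C)C)[C@H]1I(OC(=O)CC(C)C)c1c(O[C@H](C)C(=O)OC)cccc1O[C@H](C)C(=O)OC | intermediate (not isolated)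
11 | 2-[(2R,3S)-5-acetyl-3-(3-methylbutanoyloxy)-2,3-dihydro-1-benzofuran-2-yl]propan-2-ylium | C[C+](C)[C@H]1Oc2ccc(C(C)=O)cc2[C@@H]1OC(=O)CC(C)C | intermediate (not isolated)
12 | (2R,3S)-5-acetyl-2-(prop-1-en-2-yl)-2,3-dihydro-1-benzofuran-3-yl 3-methylbutanoate | CC(=C)[C@H]1Oc2ccc(C(C)=O)cc2[C@@H]1OC(=O)CC(C)C | intermediate
13 | (2R,3S)-5-[(1R)-1-hydroxyethyl]-2-(prop-1-en-2-yl)-2,3-dihydro-1-benzofuran-3-yl 3-methylbutanoate | CC(=C)[C@H]1Oc2ccc([C@@H](C)O)cc2[C@@H]1OC(=O)CC(C)C | intermediate
14 | (2R)-2-methylbutanoic acid | CC[C@@H](C)C(=O)O | starting material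
15 | (1R)-1-[(2R,3S)-3-(3-methylbutanoyloxy)-2-(prop-1-en-2-yl)-2,3-dihydro-1-benzofuran-5-yl]ethyl (2R)-2-methylbutanoate | CC(=C)[C@H]1Oc2ccc([C@@H](C)OC(=O)[C@H](C)CC)cc2[C@@H]1OC(=O)CC(C)C | intermediate
16 | (1R)-1-[(2R,3S)-2-(3-hydroxyprop-1-en-2-yl)-3-(3-methylbutanoyloxy)-2,3-dihydro-1-benzofuran-5-yl]ethyl (2R)-2-methylbutanoate | C=C(CO)[C@H]1Oc2ccc([C@@H](C)OC(=O)[C@H](C)CC)cc2[C@@H]1OC(=O)CC(C)C | intermediate (not isolated)
17 | (1R)-1-[(2R,3S)-3-(3-methylbutanoyloxy)-2-(3-oxoprop-1-en-2-yl)-2,3-dihydro-1-benzofuran-5-yl]ethyl (2R)-2-methylbutanoate (CNP0154159.1) | C=C(C=O)[C@H]1Oc2ccc([C@@H](C)OC(=O)[C@H](C)CC)cc2[C@@H]1OC(=O)CC(C)C | target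

**Totals**
Total steps: 6. Longest linear sequence: 6 (fully linear).

**Steps most likely to fail**

Step 3 (proposed new method). Risks are the competing aryl shift, acyloxy participation leading to diacyloxylation, capture of cation 11 by carboxylate, peracid epoxidation of either alkene, and low or inverted enantioselectivity. The fallback uses known chemistry and sets out from 8. Jacobsen epoxidation with (R,R)-Mn(salen)Cl (3 mol %), NaOCl and 4-phenylpyridine N-oxide in CH2Cl2 at 0 °C gives (3R,4R)-6-acetyl-3,4-epoxy-2,2-dimethylchromane F1. SN2 opening at the benzylic C4 with 9 (catalytic Cs2CO3, toluene, 60 °C) gives (3R,4S)-6-acetyl-3-hydroxy-2,2-dimethylchroman-4-yl 3-methylbutanoate F2. Tf2O and 2,6-lutidine in CH2Cl2 at −78 → 0 °C give (3R,4S)-6-acetyl-2,2-dimethyl-3-(trifluoromethanesulfonyloxy)chroman-4-yl 3-methylbutanoate F3, which contracts in the flask by the same antiperiplanar O1 shift and loss of a methyl proton. The route is rejoined at 12.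

Step 6. Risks are that the SeO2 oxidation stops at alcohol 16, attacks the C2–H, or that the hot, mildly acidic medium eliminates 3-methylbutanoic acid to give the aromatic benzofuran. The fallback sets out from 15. Ene-type allylic chlorination with NCS and catalytic PhSeCl in CH2Cl2 at rt gives (1R)-1-[(2R,3S)-2-(3-chloroprop-1-en-2-yl)-3-(3-methylbutanoyloxy)-2,3-dihydro-1-benzofuran-5-yl]ethyl (2R)-2-methylbutanoate F4. Ganem oxidation of this allylic chloride with trimethylamine N-oxide in DMSO at rt gives the enal, and the route is rejoined at 17.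

Step 1. The risk is a low yield in the boronic-acid condensation with the deactivated 4-bromophenol. The fallback sets out from 1. O-alkylation with 3-chloro-3-methylbut-1-yne (K2CO3, KI, catalytic CuCl2, acetone, reflux) gives 1-bromo-4-[(2-methylbut-3-yn-2-yl)oxy]benzene F5. Heating this in N,N-diethylaniline at 190 °C (propargyl Claisen rearrangement, 1,5-H shift, oxa-6π closure) rejoins the route at 4.

**Further compounds**
F1 | step 3 | (3R,4R)-6-acetyl-3,4-epoxy-2,2-dimethylchromane | CC1(C)Oc2ccc(C(C)=O)cc2[C@H]3O[C@@H]13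
F2 | step 3 | (3R,4S)-6-acetyl-3-hydroxy-2,2-dimethylchroman-4-yl 3-methylbutanoate | CC1(C)Oc2ccc(C(C)=O)cc2[C@H](OC(=O)CC(C)C)[C@H]1O
F3 | step 3 | (3R,4S)-6-acetyl-2,2-dimethyl-3-(trifluoromethanesulfonyloxy)chroman-4-yl 3-methylbutanoate | CC1(C)Oc2ccc(C(C)=O)cc2[C@H](OC(=O)CC(C)C)[C@H]1OS(=O)(=O)C(F)(F)F
F4 | step 6 | (1R)-1-[(2R,3S)-2-(3-chloroprop-1-en-2-yl)-3-(3-methylbutanoyloxy)-2,3-dihydro-1-benzofuran-5-yl]ethyl (2R)-2-methylbutanoate | C=C(CCl)[C@H]1Oc2ccc([C@@H](C)OC(=O)[C@H](C)CC)cc2[C@@H]1OC(=O)CC(C)C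
F5 | step 1 | 1-bromo-4-[(2-methylbut-3-yn-2-yl)oxy]benzene | CC(C)(C#C)Oc1ccc(Br)cc1
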